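**Target:** 8-{(Z)-2-[(1R,6R)-6-(5,7-dimethoxy-2-oxo-2H-chromen-8-yl)-1,4-dimethylcyclohex-3-en-1-yl]ethenyl}-5,7-dimethoxy-2H-chromen-2-one (compound 32).

## Analysis of the target

The target is a dimeric coumarin built on a 1,4-dimethylcyclohex-3-ene ring (C1 quaternary, C2 and C3 methylene, C4(CH3)=C5, C6 methine). C6 is bonded to C8 of a 5,7-dimethoxycoumarin (coumarin B), and C1 carries a (Z)-ethenyl bridge (Cb at the ring, Ca at the arene) to C8 of a second 5,7-dimethoxycoumarin (coumarin A). The two stereocentres are adjacent, C1 (R) and C6 (R). The aryl group at C6 and the styryl arm at C1 lie on the same ring face, with the C1 methyl on the other. The sensitive groups are two pyranone lactones (opened by hydroxide or alkoxide), a Z-styrene on an electron-rich arene (isomerised by acid, iodine or light) and a trisubstituted alkene whose allylic carbon C6 is also benzylic. The hard points are the C6–C8 bond, which joins a secondary carbon beside a quaternary centre to an arene carbon flanked by two oxygens, the absolute and relative control of the C1/C6 pair, and a Z alkene on a neopentyl carbon. Rotation about the C6–C8 bond will be slow, but the target defines no axis, so rotamers are not a stereochemical issue. The strategy rests on ring B: C8 sits between C8a–O and C7–OCH3 with C5–OCH3 para to it. That is the pattern formed when an ynol silyl ether (supplying C8 and C7) joins a 3-methoxy vinylketene (supplying C8a, C4a, C5 and C6), so the arene can be grown on C6 from a linear alkyne instead of being attached to it.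

## Retrosynthetic reasoning

The Z alkene Ca=Cb is taken back to the triple bond of alkyne 31. Syn addition of hydrogen fixes the cis geometry by mechanism, whereas olefination of neopentyl aldehyde 27 with a benzylic ylide would leave it open. The forward step must stop at the alkene and spare the ring alkene and both lactones.

Alkyne 31 is cut at the sp–sp2 bond between Ca and C8 of coumarin A. This gives terminal alkyne 28 and aryl iodide 30, one step from commercial coumarin 29. Coumarin A therefore enters whole and late, and the coupling only has to cope with a hindered, electron-rich iodide.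

Ca of 28 is removed by one-carbon homologation from aldehyde 27, which comes from neopentyl alcohol 26. C1 has no hydrogen, so this arm can be oxidised and homologated under base without risk to the stereocentre.

The pyranone of coumarin B is opened next. The C3=C4 bond and the lactone C–O bond of 24 go back to salicylaldehyde 22 (through cinnamate 23), and the formyl carbon is cut from C4a to give phenol 21. Between 24 and 26 only the oxygen substituents change (25). Cutting here keeps the crowded C6–C8 bond intact, and the free hydroxyl of 21 decides which ortho oxygen becomes the ring oxygen.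

The benzene ring of 21 is the key disconnection. The bonds C8–C8a, C7–C6 and C8a–C4a are cut, leaving siloxyalkyne 14 (C8 and C7) and vinylketene 17 (C8a, C4a, C5, C6), which is stored as cyclobutenone 16, one alkoxy exchange from commercial 15. The ring is cut rather than the C6–C8 bond because a direct arylation would force a doubly ortho-oxygenated carbon onto a secondary carbon beside a quaternary centre. The annulation brings only a linear alkyne to C6, and the polarity of the partners fixes the 1,3,5-oxygen pattern. The forward step must give one regioisomer and leave C1 and C6 untouched.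

The ynol ether of 14 is traced through ynolate 13 and dibromide 12 to ester 11. The two alkyne carbons and the oxygen are the α-carbon, carbonyl carbon and carbonyl oxygen of an acetate side chain. This avoids an aldehyde at C6, whose α-hydrogen would be both allylic and enolisable.

The C6–Cα bond of 11 is cut as a [3,3] shift through ketene acetal 10, returning tertiary allylic alcohol 9 with the double bond at C5=C6. The gain is stereochemical: the new bond must form on the face that carries the C4–O bond, so C6 is set from C4.

The C4 hydroxyl of 9 (and of diol 8) comes from the epoxide of 5 by opening at C5 and elimination toward C6 (through 6 and 7). The epoxide comes from alcohol 4 by hydroxyl-directed oxygen transfer. This places the C4 oxygen cis to the C1 arm, so C1 controls C4 and, through it, C6.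

Alcohol 4 is the reduction product of aldehyde 3, whose ring is cut at C1–C6 and C2–C3 into diene 1 and dienophile 2. This Diels–Alder reaction already places the double bond and both methyl groups as in the target. Run under a chiral Lewis acid, it sets the only stereocentre that is not derived from another.

## Alternatives that were turned down

Alternative 1: The cyclohexene is cut at C5–C6 and at C1–CH3 on a coumarin template, the 3-alkylcoumarin A1. Its benzene ring is the future arene of ring B and its lactone carbonyl is the future Cb; the C4=C5 bond would be closed later by ring-closing metathesis. The forward key step is a copper-catalysed conjugate addition of a vinyl Grignard reagent to C4 of A1 under a chiral ferrocenyl bisphosphine, with C-methylation in the same flask, giving dihydrocoumarin A2 with vinyl trans to methyl.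
- For: the arene is bought with all three oxygens in place, both stereocentres form in one operation, and the lactone ties the aryl group and the future Cb to the same face. The route would need roughly half the steps of the chosen one.
- Against: the acceptor carbon is the β-carbon of an α-alkylated enoate and lies peri to the C5 methoxy group. Additions of this kind are at their best with 3-unsubstituted coumarins and alkyl Grignard reagents, and sp2 nucleophiles usually transfer more slowly and less selectively. Conversion and enantioselectivity are therefore both in doubt at the step that carries all the stereochemistry. Attack of the Grignard reagent on the lactone carbonyl also competes.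
- Comparison: A2 is stronger on convergence and step count. The chosen strategy offers instead a stereochemical relay that rests on one well-precedented catalytic step and an intramolecular chirality transfer, and it never forms a bond at C6 next to ortho substituents. The pyranone of ring B has to be built on the released phenol in both routes.

Alternative 2: The bonds C8–C6, C6–C1 and O–Cb are cut, pairing phenol A3 with dienal A4. In the forward key step an ammonium carboxylate condenses an ortho carbon of A3 with the aldehyde of A4 to the vinyl quinone methide A5. Its tethered enol ether then adds in a hetero-Diels–Alder reaction under a chiral phosphoric acid, closing the cyclohexene and a temporary pyran to give acetal A6.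
- For: it is the shortest plan. Ring, both stereocentres and the cis relation arise in one step from an acyclic chain, and Cb emerges at the aldehyde oxidation level.
- Against: three selectivities have to be won at once. A3 can react at C2 or C4. A5 would normally undergo six-electron oxa-electrocyclisation, which the attack of a trisubstituted enol ether forming a quaternary carbon must outrun. The achiral ammonium salt also opens a racemic pathway beside the chiral acid. The enol ether geometry of A4 must be controlled as well.
- Comparison: A6 is clearly superior in step economy. The chosen strategy spreads the risk over steps with close analogy, and its arene regiochemistry is fixed by the polarity of an alkyne, not by competition between ring positions.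

Alternative 3: The bonds C1–C2 and C5–C6 are cut, with formylcoumarin A7 as dienophile and silyl diene A8 as diene. In the forward key step a chiral Lewis acid, chelated by the formyl and lactone carbonyls, promotes the Diels–Alder addition to the cis-fused adduct A9. Its allylsilane would later shift the alkene to C4=C5 by protodesilylation.
- For: the dienophile is doubly activated, the two stereocentres form together, and the cis fusion places the aryl group and the lactone carbonyl (future Cb) on one face.
- Against: cycloaddition at the coumarin C3=C4 bond costs styrene conjugation, and the C5 methoxy group shields C4 just where the silyl-bearing diene terminus must bond. Enantioselective catalysis for this dienophile class has no close analogy. Afterwards the formyl group must be deoxygenated to the C1 methyl in the presence of a lactone, and the lactone carbonyl must be turned into Cb.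
- Comparison: A9 reaches the carbocycle in fewer steps and is equal to the chosen route in having to rebuild the pyranone of ring B. The chosen strategy avoids the neopentyl deoxygenation and confines its uncertainty to one thermal step without stereochemical consequences.

Key step: step 10

Assumption: the (S)-prolinol-derived oxazaborolidinium salt is taken to be the antipode that gives (S)-3; if its facial sense is the reverse, the mirror-image catalyst is used and nothing else changes.

## Route

Step 1
Reactants: 1 isoprene; 2 methacrolein
Product: 3 (S)-1,4-dimethylcyclohex-3-ene-1-carbaldehyde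
Conditions: (S)-1-(2-methylphenyl)-3,3-diphenyltetrahydro-1H,3H-pyrrolo[1,2-c][1,3,2]oxazaborole·HN(SO2CF3)2 (10 mol %), CH2Cl2, −78 °C
Reagents that add atoms: none
Why: Catalytic enantioselective Diels–Alder reaction; the 2-methyl group of the diene directs the 1,4-("para") adduct, and the N-protonated oxazaborolidine binds the s-trans enal so that one face of the dienophile is open, which sets C1.

Step 2
Reactants: 3 (S)-1,4-dimethylcyclohex-3-ene-1-carbaldehyde
Product: 4 [(S)-1,4-dimethylcyclohex-3-en-1-yl]methanol
Conditions: NaBH4, MeOH, 0 °C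
Reagents that add atoms: none
Why: Hydride 1,2-reduction of the aldehyde; the quaternary centre is not touched.

Step 3
Reactants: 4 [(S)-1,4-dimethylcyclohex-3-en-1-yl]methanol
Product: 5 [(1S,3S,6R)-3,6-dimethyl-7-oxabicyclo[4.1.0]heptan-3-yl]methanol (epoxide oxygen cis to the CH2OH arm)
Conditions: VO(acac)2 (2 mol %), t-BuOOH, CH2Cl2, 0 °C → rt
Reagents that add atoms: tert-butyl hydroperoxide, CC(C)(C)OO
Why: Hydroxyl-directed epoxidation: the vanadium-bound alcohol, with its arm axial, delivers the coordinated peroxide only to the face of C4=C5 syn to that arm, which sets C4 and C5. The syn epoxide cannot be opened by its own hydroxyl, because backside attack is geometrically excluded.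

Step 4
Reactants: 5 [(1S,3S,6R)-3,6-dimethyl-7-oxabicyclo[4.1.0]heptan-3-yl]methanol
Product: 8 (1R,4S)-4-(hydroxymethyl)-1,4-dimethylcyclohex-2-en-1-ol, via hydroxy selenide 6 (not isolated), via selenoxide 7 (not isolated)
Conditions: (PhSe)2, NaBH4, EtOH, reflux; then 30 % H2O2, THF, 0 °C → rt
Reagents that add atoms: none
Why: Epoxide-to-allylic-alcohol transposition by selenide opening and selenoxide syn-elimination: the selenolate attacks the secondary carbon C5 with inversion (trans-diaxial opening), so the C4–O bond keeps its configuration. The selenoxide can eliminate only toward C6, because C4 has no hydrogen.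

Step 5
Reactants: 8 (1R,4S)-4-(hydroxymethyl)-1,4-dimethylcyclohex-2-en-1-ol
Product: 9 (1R,4S)-4-[(tert-butyldimethylsilyloxy)methyl]-1,4-dimethylcyclohex-2-en-1-ol
Conditions: t-BuMe2SiCl, imidazole, CH2Cl2, 0 °C
Reagents that add atoms: tert-butyldimethylsilyl chloride, CC(C)(C)[Si](C)(C)Cl
Why: Silylation of the primary hydroxyl is much faster than that of the tertiary allylic one, so the mono-ether should form and leave the C4 hydroxyl free.

Step 6
Reactants: 9 (1R,4S)-4-[(tert-butyldimethylsilyloxy)methyl]-1,4-dimethylcyclohex-2-en-1-ol
Product: 11 ethyl 2-[(1R,6S)-6-[(tert-butyldimethylsilyloxy)methyl]-3,6-dimethylcyclohex-2-en-1-yl]acetate, via ketene acetal 10 (not isolated)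
Conditions: CH3C(OEt)3, EtCO2H (cat.), 140 °C, EtOH distilled off
Reagents that add atoms: triethyl orthoacetate, CCOC(C)(OCC)OCC
Why: Johnson–Claisen rearrangement: orthoester exchange and loss of ethanol give ketene acetal 10, whose [3,3] shift is suprafacial. The new C6–C bond therefore forms on the face from which the C4–O bond leaves, cis to the silyloxymethyl arm, and the alkene returns to C4=C5; C6 is thus set by relay from C1.

Step 7
Reactants: 11 ethyl 2-[(1R,6S)-6-[(tert-butyldimethylsilyloxy)methyl]-3,6-dimethylcyclohex-2-en-1-yl]acetate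
Product: 12 ethyl 2,2-dibromo-2-[(1R,6S)-6-[(tert-butyldimethylsilyloxy)methyl]-3,6-dimethylcyclohex-2-en-1-yl]acetate
Conditions: LiN(SiMe3)2, THF, −78 °C, then BrCCl2CCl2Br; enolisation and bromination run twice in one flask
Reagents that add atoms: 1,2-dibromo-1,1,2,2-tetrachloroethane, BrC(Cl)(Cl)C(Cl)(Cl)Br
Why: Two rounds of ester enolate formation and electrophilic bromination at the only enolisable carbon; C6 is β to the ester and is not deprotonated at this temperature.

Step 8
Reactants: 12 ethyl 2,2-dibromo-2-[(1R,6S)-6-[(tert-butyldimethylsilyloxy)methyl]-3,6-dimethylcyclohex-2-en-1-yl]acetate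
Product: 14 tert-butyl{[(1S,6R)-1,4-dimethyl-6-[(triisopropylsilyloxy)ethynyl]cyclohex-3-en-1-yl]methoxy}dimethylsilane, via lithium ynolate 13 (not isolated)
Conditions: t-BuLi (4 equiv), THF, −78 → 0 °C; then i-Pr3SiOSO2CF3 (2.2 equiv), −78 °C → rt
Reagents that add atoms: triisopropylsilyl trifluoromethanesulfonate, CC(C)[Si](OS(=O)(=O)C(F)(F)F)(C(C)C)C(C)C
Why: Ynolate formation from an α,α-dibromo ester: two bromine–lithium exchanges give the α-lithiated ester enolate, which expels lithium ethoxide to ynolate 13. The bulky silyl triflate then reacts at oxygen, as is usual for triisopropylsilyl electrophiles with ynolates, and C6 is not involved.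

Step 9
Reactants: 15 3-ethoxycyclobut-2-en-1-one
Product: 16 3-methoxycyclobut-2-en-1-one
Conditions: MeOH, camphorsulfonic acid (cat.), rt; Et3N quench, distillation
Reagents that add atoms: methanol, CO
Why: Acid-catalysed alkoxy exchange of a vinylogous ester (addition of methanol to the protonated enone and loss of ethanol), driven by methanol as solvent.

Step 10
Reactants: 14 tert-butyl{[(1S,6R)-1,4-dimethyl-6-[(triisopropylsilyloxy)ethynyl]cyclohex-3-en-1-yl]methoxy}dimethylsilane; 16 3-methoxycyclobut-2-en-1-one
Product: 21 2-[(1R,6S)-6-[(tert-butyldimethylsilyloxy)methyl]-3,6-dimethylcyclohex-2-en-1-yl]-5-methoxy-3-(triisopropylsilyloxy)phenol, via vinylketene 17 (not isolated), via vinylcyclobutenone 18 (not isolated), via dienylketene 19 (not isolated), via cyclohexadienone 20 (not isolated)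
Conditions: 16 (1.3 equiv), PhMe, 80 °C, then 110 °C
Reagents that add atoms: none
Why: Danheiser benzannulation in its ynol silyl ether form; the closest known case is the thermal union of 3-alkylcyclobutenones with triisopropylsilyl ynol ethers to give 2-substituted resorcinol monosilyl ethers. On heating, 16 opens by four-electron conrotatory cleavage to vinylketene 17, and the nucleophilic alkyne carbon of 14 (the one bonded to C6) attacks the ketene carbonyl carbon, so the [2+2] cycloaddition makes C8–C8a and C7–C6 and closes the transient four-membered ring of 18. A second four-electron opening gives dienylketene 19; it is reversible, so the geometry with the methoxyvinyl group turned toward the ketene is drained by six-electron disrotatory electrocyclisation, which forms C8a–C4a and closes the benzene ring as dienone 20, and enolisation gives 21. No stereocentre is created: the sp3 carbon of 18 becomes planar again, and C1 and C6 carry only a linear alkyne into the step, so both pass unchanged. The selectivity that matters is regiochemical and is secured by the oxygen lone pair of the ynol ether, which polarises the triple bond so that the cyclohexenyl-bearing carbon ends between the free hydroxyl and the silyloxy group, with OCH3 para to it. The same polarisation gives chemoselectivity, since the electron-rich alkyne should capture 17 far faster than the trisubstituted ring alkene. The 3-alkoxy group on the cyclobutenone is the less usual element and is expected to slow the first ring opening, hence the two temperature stages.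

Step 11
Reactants: 21 2-[(1R,6S)-6-[(tert-butyldimethylsilyloxy)methyl]-3,6-dimethylcyclohex-2-en-1-yl]-5-methoxy-3-(triisopropylsilyloxy)phenol
Product: 22 3-[(1R,6S)-6-[(tert-butyldimethylsilyloxy)methyl]-3,6-dimethylcyclohex-2-en-1-yl]-2-hydroxy-6-methoxy-4-(triisopropylsilyloxy)benzaldehyde
Conditions: MgCl2, Et3N, (CH2O)n, MeCN, reflux
Reagents that add atoms: formaldehyde (as paraformaldehyde), C=O
Why: Magnesium-mediated ortho-formylation (Casnati–Skattebøl): the magnesium phenoxide delivers formaldehyde to its only free ortho position, the future C4a between the hydroxyl and the methoxy group, and a second formaldehyde accepts hydride to give the aldehyde. The silyl ether oxygen cannot direct, which tells the two ortho oxygens apart.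

Step 12
Reactants: 22 3-[(1R,6S)-6-[(tert-butyldimethylsilyloxy)methyl]-3,6-dimethylcyclohex-2-en-1-yl]-2-hydroxy-6-methoxy-4-(triisopropylsilyloxy)benzaldehyde
Product: 24 8-[(1R,6S)-6-[(tert-butyldimethylsilyloxy)methyl]-3,6-dimethylcyclohex-2-en-1-yl]-5-methoxy-7-(triisopropylsilyloxy)-2H-chromen-2-one, via cinnamate 23 (not isolated)
Conditions: Ph3P=CHCO2Et, PhNEt2, reflux
Reagents that add atoms: ethyl (triphenylphosphoranylidene)acetate, CCOC(=O)C=P(c1ccccc1)(c1ccccc1)c1ccccc1
Why: Wittig olefination gives the E-cinnamate 23, which at the temperature of boiling diethylaniline isomerises and lactonises onto the free phenol. This is the standard one-flask coumarin synthesis from salicylaldehydes and closes the pyranone of ring B.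

Step 13
Reactants: 24 8-[(1R,6S)-6-[(tert-butyldimethylsilyloxy)methyl]-3,6-dimethylcyclohex-2-en-1-yl]-5-methoxy-7-(triisopropylsilyloxy)-2H-chromen-2-one
Product: 25 7-hydroxy-8-[(1R,6S)-6-(hydroxymethyl)-3,6-dimethylcyclohex-2-en-1-yl]-5-methoxy-2H-chromen-2-one
Conditions: Bu4NF, THF, 0 °C → rt
Reagents that add atoms: none
Why: Fluoride cleaves the aryl triisopropylsilyl ether and the primary tert-butyldimethylsilyl ether in one operation; the lactone should be stable to Bu4NF at this temperature.

Step 14
Reactants: 25 7-hydroxy-8-[(1R,6S)-6-(hydroxymethyl)-3,6-dimethylcyclohex-2-en-1-yl]-5-methoxy-2H-chromen-2-one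
Product: 26 8-[(1R,6S)-6-(hydroxymethyl)-3,6-dimethylcyclohex-2-en-1-yl]-5,7-dimethoxy-2H-chromen-2-one
Conditions: MeI, K2CO3, acetone, reflux
Reagents that add atoms: iodomethane, CI
Why: Williamson etherification: carbonate deprotonates only the acidic 7-hydroxycoumarin, so the phenol is methylated and the neopentyl alcohol stays free.

Step 15
Reactants: 26 8-[(1R,6S)-6-(hydroxymethyl)-3,6-dimethylcyclohex-2-en-1-yl]-5,7-dimethoxy-2H-chromen-2-one
Product: 27 (1S,6R)-6-(5,7-dimethoxy-2-oxo-2H-chromen-8-yl)-1,4-dimethylcyclohex-3-ene-1-carbaldehyde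
Conditions: Dess–Martin periodinane, NaHCO3, CH2Cl2, 0 °C → rt
Reagents that add atoms: none
Why: Dess–Martin oxidation tolerates the electron-rich arene, the lactone and the alkene and stops at the aldehyde, which has no α-hydrogen and cannot epimerise.

Step 16
Reactants: 27 (1S,6R)-6-(5,7-dimethoxy-2-oxo-2H-chromen-8-yl)-1,4-dimethylcyclohex-3-ene-1-carbaldehyde
Product: 28 8-[(1R,6S)-6-ethynyl-3,6-dimethylcyclohex-2-en-1-yl]-5,7-dimethoxy-2H-chromen-2-one
Conditions: dimethyl (1-diazo-2-oxopropyl)phosphonate, K2CO3, MeOH, 0 °C → rt
Reagents that add atoms: dimethyl (1-diazo-2-oxopropyl)phosphonate, COP(=O)(OC)C(=[N+]=[N-])C(C)=O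
Why: Seyferth–Gilbert homologation with the Ohira–Bestmann reagent: the diazomethylphosphonate anion adds to the aldehyde, and loss of phosphate and N2 with a 1,2-hydride shift gives the terminal alkyne. Any transient opening of the lactone by methoxide is reversed on acidic work-up.

Step 17
Reactants: 29 5,7-dimethoxy-2H-chromen-2-one
Product: 30 8-iodo-5,7-dimethoxy-2H-chromen-2-one
Conditions: N-iodosuccinimide, CF3CO2H (cat.), MeCN, rt
Reagents that add atoms: N-iodosuccinimide, O=C1CCC(=O)N1I
Why: Electrophilic aromatic iodination; C8 is para to the 5-methoxy and ortho to the 7-methoxy group and less hindered than C6, which is wedged between two methoxy groups, so the 8-iodide should be the main product.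

Step 18
Reactants: 28 8-[(1R,6S)-6-ethynyl-3,6-dimethylcyclohex-2-en-1-yl]-5,7-dimethoxy-2H-chromen-2-one; 30 8-iodo-5,7-dimethoxy-2H-chromen-2-one
Product: 31 8-{[(1S,6R)-6-(5,7-dimethoxy-2-oxo-2H-chromen-8-yl)-1,4-dimethylcyclohex-3-en-1-yl]ethynyl}-5,7-dimethoxy-2H-chromen-2-one
Conditions: PdCl2(PPh3)2 (5 mol %), CuI (10 mol %), Et3N, DMF, 60 °C, degassed
Reagents that add atoms: none
Why: Sonogashira coupling of a terminal alkyne with an aryl iodide; the iodide is chosen because the electron-rich, doubly ortho-substituted arene undergoes oxidative addition slowly.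

Step 19
Reactants: 31 8-{[(1S,6R)-6-(5,7-dimethoxy-2-oxo-2H-chromen-8-yl)-1,4-dimethylcyclohex-3-en-1-yl]ethynyl}-5,7-dimethoxy-2H-chromen-2-one
Product: 32 8-{(Z)-2-[(1R,6R)-6-(5,7-dimethoxy-2-oxo-2H-chromen-8-yl)-1,4-dimethylcyclohex-3-en-1-yl]ethenyl}-5,7-dimethoxy-2H-chromen-2-one
Conditions: H2 (1 atm), Pd on CaCO3 poisoned with Pb(OAc)2, quinoline, EtOAc, rt
Reagents that add atoms: none
Why: Lindlar semihydrogenation: syn delivery of hydrogen on the poisoned surface gives the Z alkene, and the hindered trisubstituted ring alkene and the conjugated lactone double bonds should not be reduced under these conditions.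

## Compound list

1 | isoprene | C=CC(C)=C | starting material
2 | methacrolein | CC(=C)C=O | starting material
3 | (S)-1,4-dimethylcyclohex-3-ene-1-carbaldehyde | O=C[C@@]1(C)CCC(C)=CC1 | intermediate
4 | [(S)-1,4-dimethylcyclohex-3-en-1-yl]methanol | OC[C@@]1(C)CCC(C)=CC1 | intermediate
5 | [(1S,3S,6R)-3,6-dimethyl-7-oxabicyclo[4.1.0]heptan-3-yl]methanol (epoxide cis to CH2OH) | OC[C@@]1(C)CC[C@@]2(C)O[C@H]2C1 | intermediate
6 | hydroxy selenide, (1R,2R,4S)-4-(hydroxymethyl)-1,4-dimethyl-2-(phenylselanyl)cyclohexan-1-ol (formed in the flask, step 4) | OC[C@@]1(C)CC[C@@](C)(O)[C@H]([Se]c2ccccc2)C1 | intermediate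
7 | selenoxide of 6, either configuration at selenium (formed in the flask, step 4) | OC[C@@]1(C)CC[C@@](C)(O)[C@H]([Se](=O)c2ccccc2)C1 | intermediate
8 | (1R,4S)-4-(hydroxymethyl)-1,4-dimethylcyclohex-2-en-1-ol (cis diol) | OC[C@@]1(C)CC[C@@](C)(O)C=C1 | intermediate
9 | (1R,4S)-4-[(tert-butyldimethylsilyloxy)methyl]-1,4-dimethylcyclohex-2-en-1-ol | CC(C)(C)[Si](C)(C)OC[C@@]1(C)CC[C@@](C)(O)C=C1 | intermediate
10 | ketene acetal, tert-butyl{[(1S,4R)-4-[(1-ethoxyethenyl)oxy]-1,4-dimethylcyclohex-2-en-1-yl]methoxy}dimethylsilane (formed in the flask, step 6) | CC(C)(C)[Si](C)(C)OC[C@@]1(C)CC[C@@](C)(OC(=C)OCC)C=C1 | intermediate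
11 | ethyl 2-[(1R,6S)-6-[(tert-butyldimethylsilyloxy)methyl]-3,6-dimethylcyclohex-2-en-1-yl]acetate (acetate arm cis to the silyloxymethyl arm) | CC(C)(C)[Si](C)(C)OC[C@@]1(C)CCC(C)=C[C@H]1CC(=O)OCC | intermediate
12 | ethyl 2,2-dibromo-2-[(1R,6S)-6-[(tert-butyldimethylsilyloxy)methyl]-3,6-dimethylcyclohex-2-en-1-yl]acetate | CC(C)(C)[Si](C)(C)OC[C@@]1(C)CCC(C)=C[C@H]1C(Br)(Br)C(=O)OCC | intermediate
13 | lithium ynolate, lithium 2-[(1R,6S)-6-[(tert-butyldimethylsilyloxy)methyl]-3,6-dimethylcyclohex-2-en-1-yl]ethynolate (formed in the flask, step 8) | CC(C)(C)[Si](C)(C)OC[C@@]1(C)CCC(C)=C[C@H]1C#C[O-].[Li+] | intermediate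
14 | tert-butyl{[(1S,6R)-1,4-dimethyl-6-[(triisopropylsilyloxy)ethynyl]cyclohex-3-en-1-yl]methoxy}dimethylsilane | CC(C)(C)[Si](C)(C)OC[C@@]1(C)CCC(C)=C[C@H]1C#CO[Si](C(C)C)(C(C)C)C(C)C | intermediate
15 | 3-ethoxycyclobut-2-en-1-one | CCOC1=CC(=O)C1 | starting material
16 | 3-methoxycyclobut-2-en-1-one | COC1=CC(=O)C1 | intermediate
17 | vinylketene, 3-methoxybuta-1,3-dien-1-one (formed in the flask, step 10) | C=C(OC)C=C=O | intermediate
18 | vinylcyclobutenone, 2-(cyclohexenyl)-4-(1-methoxyethenyl)-3-(triisopropylsilyloxy)cyclobut-2-en-1-one, either configuration at the sp3 ring carbon (formed in the flask, step 10) | CC(C)(C)[Si](C)(C)OC[C@@]1(C)CCC(C)=C[C@H]1C2=C(O[Si](C(C)C)(C(C)C)C(C)C)C(C(OC)=C)C2=O | intermediate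
19 | dienylketene, 2-(cyclohexenyl)-5-methoxy-3-(triisopropylsilyloxy)hexa-1,3,5-trien-1-one, methoxyvinyl group cis to the ketene-bearing carbon (formed in the flask, step 10) | CC(C)(C)[Si](C)(C)OC[C@@]1(C)CCC(C)=C[C@H]1C(=C=O)/C(O[Si](C(C)C)(C(C)C)C(C)C)=C\C(OC)=C | intermediate
20 | cyclohexadienone, 2-(cyclohexenyl)-5-methoxy-3-(triisopropylsilyloxy)cyclohexa-2,4-dien-1-one (formed in the flask, step 10) | CC(C)(C)[Si](C)(C)OC[C@@]1(C)CCC(C)=C[C@H]1C2=C(O[Si](C(C)C)(C(C)C)C(C)C)C=C(OC)CC2=O | intermediate
21 | 2-[(1R,6S)-6-[(tert-butyldimethylsilyloxy)methyl]-3,6-dimethylcyclohex-2-en-1-yl]-5-methoxy-3-(triisopropylsilyloxy)phenol | CC(C)(C)[Si](C)(C)OC[C@@]1(C)CCC(C)=C[C@H]1c1c(O)cc(OC)cc1O[Si](C(C)C)(C(C)C)C(C)C | intermediate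
22 | 3-[(1R,6S)-6-[(tert-butyldimethylsilyloxy)methyl]-3,6-dimethylcyclohex-2-en-1-yl]-2-hydroxy-6-methoxy-4-(triisopropylsilyloxy)benzaldehyde | CC(C)(C)[Si](C)(C)OC[C@@]1(C)CCC(C)=C[C@H]1c1c(O)c(C=O)c(OC)cc1O[Si](C(C)C)(C(C)C)C(C)C | intermediate
23 | cinnamate, ethyl (E)-3-aryl-prop-2-enoate of 22 (formed in the flask, step 12) | CC(C)(C)[Si](C)(C)OC[C@@]1(C)CCC(C)=C[C@H]1c1c(O)c(/C=C/C(=O)OCC)c(OC)cc1O[Si](C(C)C)(C(C)C)C(C)C | intermediate
24 | 8-[(1R,6S)-6-[(tert-butyldimethylsilyloxy)methyl]-3,6-dimethylcyclohex-2-en-1-yl]-5-methoxy-7-(triisopropylsilyloxy)-2H-chromen-2-one | CC(C)(C)[Si](C)(C)OC[C@@]1(C)CCC(C)=C[C@H]1c1c(O[Si](C(C)C)(C(C)C)C(C)C)cc(OC)c2ccc(=O)oc12 | intermediate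
25 | 7-hydroxy-8-[(1R,6S)-6-(hydroxymethyl)-3,6-dimethylcyclohex-2-en-1-yl]-5-methoxy-2H-chromen-2-one | OC[C@@]1(C)CCC(C)=C[C@H]1c1c(O)cc(OC)c2ccc(=O)oc12 | intermediate
26 | 8-[(1R,6S)-6-(hydroxymethyl)-3,6-dimethylcyclohex-2-en-1-yl]-5,7-dimethoxy-2H-chromen-2-one | OC[C@@]1(C)CCC(C)=C[C@H]1c1c(OC)cc(OC)c2ccc(=O)oc12 | intermediate
27 | (1S,6R)-6-(5,7-dimethoxy-2-oxo-2H-chromen-8-yl)-1,4-dimethylcyclohex-3-ene-1-carbaldehyde | O=C[C@@]1(C)CCC(C)=C[C@H]1c1c(OC)cc(OC)c2ccc(=O)oc12 | intermediate
28 | 8-[(1R,6S)-6-ethynyl-3,6-dimethylcyclohex-2-en-1-yl]-5,7-dimethoxy-2H-chromen-2-one | C#C[C@@]1(C)CCC(C)=C[C@H]1c1c(OC)cc(OC)c2ccc(=O)oc12 | intermediate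
29 | 5,7-dimethoxy-2H-chromen-2-one | COc1cc(OC)c2ccc(=O)oc2c1 | starting material
30 | 8-iodo-5,7-dimethoxy-2H-chromen-2-one | COc1cc(OC)c2ccc(=O)oc2c1I | intermediate
31 | 8-{[(1S,6R)-6-(5,7-dimethoxy-2-oxo-2H-chromen-8-yl)-1,4-dimethylcyclohex-3-en-1-yl]ethynyl}-5,7-dimethoxy-2H-chromen-2-one | COc1cc(OC)c2ccc(=O)oc2c1C#C[C@@]1(C)CCC(C)=C[C@H]1c1c(OC)cc(OC)c2ccc(=O)oc12 | intermediate
32 | 8-{(Z)-2-[(1R,6R)-6-(5,7-dimethoxy-2-oxo-2H-chromen-8-yl)-1,4-dimethylcyclohex-3-en-1-yl]ethenyl}-5,7-dimethoxy-2H-chromen-2-one | COc1cc(OC)c2ccc(=O)oc2c1/C=C\[C@@]1(C)CCC(C)=C[C@H]1c1c(OC)cc(OC)c2ccc(=O)oc12 | target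

## Step count and least certain steps

Total step count: 19. Longest linear sequence: 17 steps (steps 1–8, 10–16, 18 and 19, from 1 and 2); steps 9 and 17 are one-step side branches.

Step 10 (key step). The first ring opening of 16 may be too slow at temperatures the ynol silyl ether tolerates, because the enol ether conjugation of 16 is lost on opening. In that case 14 would isomerise by silyl migration or decompose before it is captured. A second risk is acylation of the product phenol by surplus 17. The fallback sets out from 14 and makes the same vinylketene 17 at 0–25 °C by 1,4-dehydrochlorination of (E)-3-methoxybut-2-enoyl chloride F1 with Et3N in the presence of 14. The [2+2] capture then gives 18 without heating; 18 is freed of amine salt and heated alone in toluene, so that ring opening, six-electron closure and enolisation run in the absence of the alkyne. The route is rejoined at 21.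

Step 3. Facial direction may be incomplete, because the hydroxyl is three carbons from the alkene and must be axial to direct. Any anti epoxide would be carried through to the C6 epimer. The fallback replaces substrate control by reagent control on the same compounds, from 4 to 5: Shi epoxidation with the fructose-derived ketone catalyst and KHSO5 (buffered, MeCN/dimethoxymethane/water, 0 °C). The enantiomer of the ketone is chosen so that its spiro transition state matches the required face. No new compound arises.

Step 6. The tertiary allylic alcohol may ionise under acid at 140 °C (dehydration to a diene or 1,3-transposition), and orthoester exchange at the hindered oxygen may be slow. The fallback is an Ireland–Claisen rearrangement from 9. Acetylation (Ac2O, DMAP, Et3N) gives the acetate F2. LiN(i-Pr)2 and Me3SiCl in THF at −78 °C give the silyl ketene acetal F3, which rearranges on warming, with the same suprafacial transfer, to the trimethylsilyl ester F4. Aqueous work-up frees the acid F5, and EtI with K2CO3 in DMF returns to 11.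

Step 8. Base may remove HBr from 12 toward the allylic C6–H, the dianion may collapse incompletely with so bulky a substituent, or silylation may occur at carbon. The fallback sets out from 11. i-Bu2AlH at −78 °C reduces the ester to the aldehyde F6. Nonafluorobutanesulfonyl fluoride and a phosphazene base convert F6 through the alkenyl nonaflate F7, by elimination, into the terminal alkyne F8. F8 is lithiated with n-BuLi and oxidised with LiOOt-Bu (from t-BuOOH and LiN(SiMe3)2) to the same ynolate 13, which is silylated as in step 8 to rejoin the route at 14.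

Step 9. Methanol under acid may cleave the strained ring (to acetoacetate-type esters) in competition with exchange, and the volatile product may be lost on isolation. The fallback sets out from 15: hydrolysis with cold dilute aqueous HCl gives cyclobutane-1,3-dione F9, and O-methylation of its enol with Me3SiCHN2 in MeOH/toluene gives 16.

Step 19. Hydrogen uptake may be slow at an alkyne flanked by a quaternary carbon and a 2,6-disubstituted arene, and the longer contact time invites over-reduction or Z-to-E isomerisation. The fallback builds the Z alkene by olefination and cross-coupling. From 27, Stork–Zhao olefination (Ph3P+CH2I I−, NaN(SiMe3)2, THF/DMPU, −78 °C) gives the (Z)-vinyl iodide F10. Iodide 30 is converted by Miyaura borylation (bis(pinacolato)diboron, PdCl2(dppf), KOAc, dioxane) into the boronate F11. Suzuki–Miyaura coupling of F10 with F11 (Pd(PPh3)4, K3PO4, THF/water), with retention of alkene geometry, gives 32 directly.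

## Further compounds

F1 | step 10 | (E)-3-methoxybut-2-enoyl chloride | C/C(OC)=C\C(Cl)=O
F0 | step 3 | none | none
F2 | step 6 | (1R,4S)-4-[(tert-butyldimethylsilyloxy)methyl]-1,4-dimethylcyclohex-2-en-1-yl acetate | CC(C)(C)[Si](C)(C)OC[C@@]1(C)CC[C@@](C)(OC(C)=O)C=C1
F3 | step 6 | trimethylsilyl ketene acetal of F2 | CC(C)(C)[Si](C)(C)OC[C@@]1(C)CC[C@@](C)(OC(=C)O[Si](C)(C)C)C=C1
F4 | step 6 | trimethylsilyl 2-[6-[(tert-butyldimethylsilyloxy)methyl]-3,6-dimethylcyclohex-2-en-1-yl]acetate (arms cis) | CC(C)(C)[Si](C)(C)OC[C@@]1(C)CCC(C)=C[C@H]1CC(=O)O[Si](C)(C)C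
F5 | step 6 | 2-[6-[(tert-butyldimethylsilyloxy)methyl]-3,6-dimethylcyclohex-2-en-1-yl]acetic acid (arms cis) | CC(C)(C)[Si](C)(C)OC[C@@]1(C)CCC(C)=C[C@H]1CC(O)=O
F6 | step 8 | 2-[6-[(tert-butyldimethylsilyloxy)methyl]-3,6-dimethylcyclohex-2-en-1-yl]acetaldehyde (arms cis) | CC(C)(C)[Si](C)(C)OC[C@@]1(C)CCC(C)=C[C@H]1CC=O
F7 | step 8 | 2-[6-[(tert-butyldimethylsilyloxy)methyl]-3,6-dimethylcyclohex-2-en-1-yl]ethenyl nonafluorobutane-1-sulfonate (arms cis, either alkene geometry) | CC(C)(C)[Si](C)(C)OC[C@@]1(C)CCC(C)=C[C@H]1C=COS(=O)(=O)C(F)(F)C(F)(F)C(F)(F)C(F)(F)F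
F8 | step 8 | tert-butyl[(6-ethynyl-1,4-dimethylcyclohex-3-en-1-yl)methoxy]dimethylsilane (ethynyl cis to the silyloxymethyl arm) | CC(C)(C)[Si](C)(C)OC[C@@]1(C)CCC(C)=C[C@H]1C#C
F9 | step 9 | cyclobutane-1,3-dione | O=C1CC(=O)C1
F10 | step 19 | 8-[6-[(Z)-2-iodoethenyl]-3,6-dimethylcyclohex-2-en-1-yl]-5,7-dimethoxy-2H-chromen-2-one (iodoethenyl cis to the aryl group) | I/C=C\[C@@]1(C)CCC(C)=C[C@H]1c1c(OC)cc(OC)c2ccc(=O)oc12
F11 | step 19 | 5,7-dimethoxy-8-(4,4,5,5-tetramethyl-1,3,2-dioxaborolan-2-yl)-2H-chromen-2-one | COc1cc(OC)c2ccc(=O)oc2c1B1OC(C)(C)C(C)(C)O1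
A1 | alternative 1 | 5,7-dimethoxy-3-(3-methylbut-3-en-1-yl)-2H-chromen-2-one | COc1cc(OC)c2cc(CCC(C)=C)c(=O)oc2c1
A2 | alternative 1 | 4-ethenyl-5,7-dimethoxy-3-methyl-3-(3-methylbut-3-en-1-yl)-3,4-dihydro-2H-chromen-2-one (vinyl trans to CH3) | C=C[C@H]1c2c(OC)cc(OC)cc2OC(=O)[C@@]1(C)CCC(C)=C
A3 | alternative 2 | 3,5-dimethoxyphenol | COc1cc(O)cc(OC)c1
A4 | alternative 2 | (2E)-7-methoxy-3,6-dimethylhepta-2,6-dienal | O=C/C=C(\C)CCC(C)=COC
A5 | alternative 2 | 6-(7-methoxy-3,6-dimethylhepta-2,6-dien-1-ylidene)-3,5-dimethoxycyclohexa-2,4-dien-1-one | O=C1C=C(OC)C=C(OC)C1=CC=C(C)CCC(C)=COC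
A6 | alternative 2 | cis-fused 1,3,6-trimethoxy-6a,9-dimethyl-6a,7,8,10a-tetrahydro-6H-benzo[c]chromene (either configuration at the acetal carbon) | COC1Oc2cc(OC)cc(OC)c2[C@@H]2C=C(C)CC[C@]12C
A7 | alternative 3 | 5,7-dimethoxy-2-oxo-2H-chromene-3-carbaldehyde | COc1cc(OC)c2cc(C=O)c(=O)oc2c1
A8 | alternative 3 | (E)-trimethyl(2-methylbuta-1,3-dien-1-yl)silane | C=C/C(C)=C/[Si](C)(C)C
A9 | alternative 3 | cis-fused 1,3-dimethoxy-9-methyl-6-oxo-10-(trimethylsilyl)-7,10,10a-trihydro-6H-benzo[c]chromene-6a-carbaldehyde (either configuration at the silyl-bearing carbon) | O=C[C@]12CC=C(C)C([Si](C)(C)C)[C@H]1c1c(OC)cc(OC)cc1OC2=O
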